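**Retrosynthetic overview**
- The last ring to close is ring D, the bridged bicyclo[3.2.1]octane. The C13–C16 bond forms by intramolecular enolate displacement of a C13 allylic acetate. The two ring alkenes are then hydrogenated.
- Ring C, the C20–O–C7 δ-lactone and the quaternary C8 form together in one domino Knoevenagel/intramolecular Diels–Alder reaction (key step 2). An acylacrylate tethered through the C20 ester adds to a dienyl acetate carried on C9.
- Ring A and the C4/C5/C10 stereotriad form in an intermolecular Diels–Alder reaction of an α-methylbutenolide with a semicyclic diene (key step 1). The butenolide is made from (S)-γ-hydroxymethylbutyrolactone, whose stereocentre directs the face of attack and is then excised by diol cleavage. C6 becomes the methyl acetal.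
- Rings form in this order: A with the THF lactone, then C with the δ-lactone, then D.

Assumption (one line): the C6 methyl acetal is taken as the thermodynamic exo-OMe anomer, cis to H5 and C18. C16 is α to the C15 ketone and equilibrates under the basic cyclisation to the natural epimer.

---

**Step 1**
Reactants: 1, (S)-5-(hydroxymethyl)dihydrofuran-2(3H)-one (from L-glutamic acid)
Product: 2, (S)-5-(TBSOCH2)dihydrofuran-2(3H)-one
Conditions: TBSCl, imidazole, DMF, 0 °C → rt
Reagents that add atoms: TBSCl, C(C)(C)(C)[Si](C)(C)Cl
Why: Silylation of the primary alcohol protects it and keeps the (S) centre that directs the later cycloaddition.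

**Step 2**
Reactants: 2
Product: 3, (5S)-5-(TBSOCH2)-3-methyl-dihydrofuran-2(3H)-one (α-epimer mixture)
Conditions: LDA, THF, –78 °C; then MeI
Reagents that add atoms: MeI, CI
Why: Enolate alkylation installs the future C18 methyl; the α-stereocentre is destroyed in step 4, so its configuration is irrelevant.

**Step 3**
Reactants: 3
Product: 4, (5S)-5-(TBSOCH2)-3-methyl-3-(phenylselanyl)-dihydrofuran-2(3H)-one
Conditions: LDA, THF, –78 °C; then PhSeCl
Reagents that add atoms: PhSeCl, Cl[Se]c1ccccc1
Why: The enolate is trapped at carbon by the selenium electrophile (α-selenation).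

**Step 4**
Reactants: 4
Product: 5, (S)-5-(TBSOCH2)-3-methylfuran-2(5H)-one
Conditions: H2O2, pyridine, CH2Cl2, 0 °C → rt
Reagents that add atoms: none
Why: Selenoxide syn-elimination into the ring (C4–H) gives the conjugated α-methylbutenolide; the (S) carbon is untouched.

**Step 5**
Reactants: 6, 2,2-dimethyl-1,3-dioxan-5-one; 7, allyltriphenylphosphonium bromide
Product: 8, 2,2-dimethyl-5-(prop-2-en-1-ylidene)-1,3-dioxane
Conditions: 7, n-BuLi, THF, 0 °C; then 6, –78 °C → rt
Reagents that add atoms: none (both partners are numbered reactants)
Why: Wittig olefination gives a symmetric semicyclic diene. Its two CH2O arms are identical, so there is no E/Z issue at C10.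

**Step 6 (key cycloaddition 1)**
Reactants: 5; 8
Product: 9, spiro[dioxane–cyclohexene] cis-fused to the γ-lactone (ring A and THF lactone; C4, C5, C10 set)
Conditions: toluene, BHT, 120 °C, sealed tube, 72 h
Reagents that add atoms: none
Why: Intermolecular Diels–Alder. The diene attacks the butenolide face anti to the CH2OTBS group, which sets C4 and C5 in the natural ent sense. The cis-fused lactone places C18 and H5 cis, and the arm of the spiro centre cis to the lactone becomes C20 (cis to C19). Joining C10 to the CH carbon and the CH2 terminus to the α-carbon is favoured because bonding two fully substituted carbons to each other is prohibitive. The two CH2O arms are equivalent, so endo and exo give the same compound.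

**Step 7**
Reactants: 9
Product: 10, diol (C19–OH, C6–OH) bearing the CH2OTBS group
Conditions: LiAlH4, THF, 0 °C → rt
Reagents that add atoms: none
Why: Lactone reduction turns C19 into the CH2OH group and frees the C6 oxygen; the acetonide, TBS ether and alkene survive.

**Step 8**
Reactants: 10
Product: 11, triol with a free C6(OH)–CH2OH 1,2-diol
Conditions: TBAF, THF, rt
Reagents that add atoms: none
Why: Fluoride removes the silyl group to unmask the vicinal diol.

**Step 9**
Reactants: 11
Product: 12, C6 aldehyde with free C19–OH
Conditions: NaIO4, THF/H2O, 0 °C → rt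
Reagents that add atoms: none
Why: Malaprade cleavage removes the director carbon as formaldehyde, which erases the directing stereocentre and gives the C6 aldehyde.

**Step 10**
Reactants: 12
Product: 13, C6 methyl acetal (THF) with the C9- and C20-hydroxymethyl diol
Conditions: MeOH, CSA (cat.), rt
Reagents that add atoms: MeOH, CO
Why: The hydroxy-aldehyde closes to the lactol and is acetalised. The acetonide is trans-ketalised away, and the exo-OMe (cis to H5 and C18) anomer is favoured.

**Step 11**
Reactants: 13
Product: 14, C9 aldehyde (C20–CH2OH kept)
Conditions: Dess–Martin periodinane (1.0 equiv), NaHCO3, CH2Cl2, 0 °C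
Reagents that add atoms: none
Why: The equatorial C9–CH2OH is far more accessible than the axial C20–CH2OH, which sits 1,3-diaxial to the C19 methylene; steric selectivity in oxidation.

**Step 12**
Reactants: 14
Product: 15, (E)-C9=C11–I vinyl iodide
Conditions: CHI3, CrCl2, THF, 0 °C → rt
Reagents that add atoms: iodoform, IC(I)I
Why: Takai–Utimoto olefination installs C11 with high E selectivity and tolerates the free hydroxyl.

**Step 13**
Reactants: 15; 16, vinyl acetate
Product: 17, (E,E)-dienyl acetate (C9=C11–C12=C13–OAc)
Conditions: Pd(OAc)2, P(o-tol)3, Et3N, MeCN, 80 °C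
Reagents that add atoms: none
Why: Mizoroki–Heck coupling of the vinyl iodide with vinyl acetate adds C12 and C13 and gives the electron-rich dienyl acetate with retention of E,E geometry.

**Step 14**
Reactants: 17; 18, methyl 3-oxopentanoate
Product: 19, C20 propionylacetate ester
Conditions: DMAP (cat.), toluene, 110 °C (MeOH removed)
Reagents that add atoms: none
Why: Transesterification via an acylketene acylates the hindered axial alcohol and carries C7, C8, C15, C16 and C17.

**Step 15 (key cycloaddition 2)**
Reactants: 19
Product: 20, tetracycle with ring C, the δ-lactone, quaternary C8 with C15 ketone, C11=C12 alkene and C13–OAc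
Conditions: (CH2O)n, piperidinium acetate (cat.), MeCN, 60 °C
Reagents that add atoms: paraformaldehyde, C=O
Why: Tietze domino Knoevenagel/intramolecular Diels–Alder. The in-situ methylene β-ketoester is an extremely reactive dienophile. The four-atom ester tether forces the fused mode, with C9 bonding to C8 and C14 bonding to C13. Facial selectivity comes from C10. The endo ester gives the cis-fused lactone and leaves the ketone exo, as required for bridging. The all-cis outcome from the (E,E)-diene puts OAc cis to C10 and trans to C15.

**Step 16**
Reactants: 20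
Product: 21, bicyclo[3.2.1]octene (ring D closed; C11=C12 and C1=C2 still present)
Conditions: Pd(PPh3)4 (10 mol%), KHMDS, THF, –78 → 0 °C
Reagents that add atoms: none
Why: Intramolecular allylic alkylation closes C16–C13. The ketone enolate (C16) displaces the allylic acetate from the face anti to OAc, which is the face carrying C15, so C13 is set by ring constraints. C16 equilibrates to the natural epimer.

**Step 17**
Reactants: 21
Product: 22, ludongnin I
Conditions: H2 (1 atm), Pd/C, EtOAc, rt
Reagents that add atoms: none
Why: Hydrogenation of the two cis-disubstituted ring alkenes (C1=C2, C11=C12) leaves the ketone, lactone and acetal intact and creates no new stereocentres.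

---

**Compound list**

| No. | Name | SMILES | Role |
|---|---|---|---|
| 1 | (S)-5-(hydroxymethyl)dihydrofuran-2(3H)-one | O=C1CC[C@@H](CO)O1 | starting material |
| 2 | (S)-5-(TBSOCH2)-γ-butyrolactone | O=C1CC[C@@H](CO[Si](C)(C)C(C)(C)C)O1 | intermediate |
| 3 | α-methyl lactone (α-epimer mixture) | O=C1C(C)C[C@@H](CO[Si](C)(C)C(C)(C)C)O1 | intermediate |
| 4 | α-methyl-α-phenylselanyl lactone | O=C1C(C)([Se]c2ccccc2)C[C@@H](CO[Si](C)(C)C(C)(C)C)O1 | intermediate |
| 5 | (S)-5-(TBSOCH2)-3-methylfuran-2(5H)-one | O=C1O[C@H](CO[Si](C)(C)C(C)(C)C)C=C1C | intermediate |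
| 6 | 2,2-dimethyl-1,3-dioxan-5-one | CC1(C)OCC(=O)CO1 | starting material |
| 7 | allyltriphenylphosphonium bromide | C=CC[P+](c1ccccc1)(c1ccccc1)c1ccccc1.[Br-] | starting material |
| 8 | 2,2-dimethyl-5-(prop-2-en-1-ylidene)-1,3-dioxane | C=CC=C1COC(C)(C)OC1 | intermediate |
| 9 | spiro-acetonide cis-fused γ-lactone Diels–Alder adduct | [C@H]1(CO[Si](C)(C)C(C)(C)C)OC(=O)[C@]2(C)CC=CC3(COC(C)(C)OC3)[C@H]12 | intermediate |
| 10 | diol from lactone reduction (CH2OTBS retained) | OC[C@]2(C)CC=CC3(COC(C)(C)OC3)[C@@H]2[C@H](O)CO[Si](C)(C)C(C)(C)C | intermediate |
| 11 | triol after desilylation | OC[C@]2(C)CC=CC3(COC(C)(C)OC3)[C@@H]2[C@H](O)CO | intermediate |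
| 12 | C6 aldehyde with free C19–OH | OC[C@]2(C)CC=CC3(COC(C)(C)OC3)[C@@H]2C=O | intermediate |
| 13 | C6 methyl acetal, C9/C20 diol (first CO = C9, second CO = C20) | CO[C@H]1OC[C@]2(C)CC=C[C@](CO)(CO)[C@H]12 | intermediate |
| 14 | C9 aldehyde | CO[C@H]1OC[C@]2(C)CC=C[C@](C=O)(CO)[C@H]12 | intermediate |
| 15 | (E)-vinyl iodide | CO[C@H]1OC[C@]2(C)CC=C[C@](/C=C/I)(CO)[C@H]12 | intermediate |
| 16 | vinyl acetate | C=COC(C)=O | starting material |
| 17 | (E,E)-dienyl acetate | CO[C@H]1OC[C@]2(C)CC=C[C@](/C=C/C=C/OC(C)=O)(CO)[C@H]12 | intermediate |
| 18 | methyl 3-oxopentanoate | CCC(=O)CC(=O)OC | starting material |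
| 19 | C20 propionylacetate ester | CO[C@H]1OC[C@]2(C)CC=C[C@](/C=C/C=C/OC(C)=O)(COC(=O)CC(=O)CC)[C@H]12 | intermediate |
| 20 | domino Diels–Alder tetracycle (C13–OAc, C15 ethyl ketone) | CO[C@H]1OC[C@]2(C)CC=C[C@]3(COC(=O)[C@@]4(C(=O)CC)C[C@H](C=C[C@H]43)OC(C)=O)[C@H]12 | intermediate |
| 21 | bicyclo[3.2.1]octene diene-ene precursor | CO[C@H]1OC[C@]2(C)CC=C[C@]3(COC(=O)[C@@]45C[C@@H](C=C[C@H]43)[C@@H](C)C5=O)[C@H]12 | intermediate |
| 22 | ludongnin I | CO[C@H]1OC[C@]2(C)CCC[C@]3(COC(=O)[C@@]45C[C@@H](CC[C@H]43)[C@@H](C)C5=O)[C@H]12 | target |

**Total steps:** 17 (16 on the longest linear sequence, which runs 1 → 2 → 3 → 4 → 5 → 9 → … → 22; the diene 8 is made in a parallel one-step branch).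

**Three steps most likely to fail**
1. **Step 6 (ring A Diels–Alder).** The hindered semicyclic diene and the α-methylbutenolide may react slowly or give the wrong regiochemistry (a bond between two quaternary-forming carbons is disfavoured, but electronics oppose the desired mode).
   Fallback: stepwise polar annulation, a Mukaiyama–Michael addition of a silyl dienol ether to butenolide 5 followed by intramolecular alkylation to close C5–C10.
2. **Step 15 (domino Knoevenagel/Diels–Alder).** The tether must force the electronically mismatched fused mode, and the required endo-ester/exo-ketone arrangement must win. Hetero-Diels–Alder or amine cleavage of the enol acetate could compete.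
   Fallback: run the Diels–Alder with a plain acrylate tether, then form C8–C15 by acylation of the lactone enolate with a C13-tethered Weinreb amide, which is a different ring D closure.
3. **Step 16 (ring D closure).** SN2′ attack at C11 or elimination could compete with the desired C13 displacement, and C16 epimerisation is uncontrolled.
   Fallback: use the terminal-diene version of the Diels–Alder, then allylic oxidation at C13, intramolecular aldol to form the C13–C16 bond, and Barton–McCombie deoxygenation of the bridgehead alcohol.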